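**Retrosynthetic overview**

- Feature: in ring C the adjacent carbons C1 (carbonyl, on C8a) and C2 (C–OH) are both oxidised and electrophilic, and the hydroxyl has to sit on C2, next to C1, and not on C3 next to the C4 carbonyl that is peri to the C5 hydroxyl of ring B.
- Key disconnection C1–C2: a carbene turns the C8a aldehyde into an acyl anion that adds to the ethoxy-bearing alkyne carbon of the ynone on C4a; ring C is closed last (6-endo-dig) and arrives at the quinone oxidation level.
- The precursor comes from a ring B aldehyde by ethoxyacetylide addition and oxidation, with C1 carried as a silyloxymethyl group; a lactone, acid chloride or free ortho aldehyde would not survive an acetylide next to the acidic C7 methylene.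
- The pyrone is attached at C7 by Suzuki coupling of a bromomethylpyrone, and the ring A aroyl group at C6 by lithiation between Br and OMe and addition to the ring A aldehyde.
- Ring B core from 3-methoxybenzyl alcohol through 7-methoxyphthalide (C4a carbon by directed lithiation, C7–Br by iridium borylation and bromination); rings A, B and the pyrone are bought, ring C is the only ring formed.

Key step: step 12

Remark on the chemistry: ring B positions carry the numbers of the final naphthalene-1,4-dione (C4a, C5–C8, C8a; C1 on C8a, C4 on C4a), and the target is treated as the drawn 2-hydroxy-1,4-dione tautomer.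

**Route**

Step 1
Reactants: 1 3-methoxybenzyl alcohol
Product: 2 7-methoxy-2-benzofuran-1(3H)-one (7-methoxyphthalide)
Conditions: n-BuLi (2.3 equiv), TMEDA, hexane/Et2O, 0 °C → rt; CO2, −78 °C → rt; 2 M HCl
Reagents that add atoms: carbon dioxide, O=C=O
Why: Directed ortho metalation, in which the lithium alkoxide and the methoxy group together direct n-BuLi to the carbon between them (C4a), followed by carboxylation and acid lactonisation, should give the phthalide that holds C4 (lactone carbonyl) and C1 (CH2O) in differentiated form.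

Step 2
Reactants: 2 7-methoxy-2-benzofuran-1(3H)-one
Product: 4 5-bromo-7-methoxy-2-benzofuran-1(3H)-one, via aryl pinacol boronate 3 (not isolated)
Conditions: [Ir(OMe)(cod)]2 (1.5 mol %), 4,4'-di-tert-butyl-2,2'-bipyridine, B2pin2, THF, 80 °C; then CuBr2, MeOH/H2O, 80 °C
Reagents that add atoms: CuBr2, [Cu+2].[Br-].[Br-]; bis(pinacolato)diboron, CC1(C)OB(OC1(C)C)B1OC(C)(C)C(C)(C)O1 (supplies the boryl group of 3, which is replaced again)
Why: Sterically governed iridium-catalysed C–H borylation should take the only ring hydrogen without an ortho substituent (C7, meta to OMe), and copper-mediated bromodeboronation converts the boronate into the bromide, the lactone tolerating both operations.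

Step 3
Reactants: 4 5-bromo-7-methoxy-2-benzofuran-1(3H)-one
Product: 5 (5-bromo-3-methoxy-1,2-phenylene)dimethanol
Conditions: LiBH4, THF, MeOH (1 equiv), 0 °C → rt
Reagents that add atoms: none
Why: Hydride reduction of the lactone to the diol, with LiBH4 leaving the aryl bromide untouched.

Step 4
Reactants: 5 (5-bromo-3-methoxy-1,2-phenylene)dimethanol
Product: 6 [4-bromo-2-({[tert-butyl(dimethyl)silyl]oxy}methyl)-6-methoxyphenyl]methanol
Conditions: TBSCl (1.0 equiv), imidazole, CH2Cl2, −30 → 0 °C
Reagents that add atoms: tert-butyldimethylsilyl chloride, CC(C)(C)[Si](C)(C)Cl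
Why: Kinetic monosilylation should select the less hindered primary alcohol on C8a (one ortho hydrogen) over the C4a carbinol, which is flanked by OMe and the other arm and hydrogen-bonded to the methoxy oxygen.

Step 5
Reactants: 6 [4-bromo-2-({[tert-butyl(dimethyl)silyl]oxy}methyl)-6-methoxyphenyl]methanol; 7 2,4-dimethoxy-6-methylbenzaldehyde
Product: 8 rac-[6-bromo-4-({[tert-butyl(dimethyl)silyl]oxy}methyl)-3-(hydroxymethyl)-2-methoxyphenyl](2,4-dimethoxy-6-methylphenyl)methanol
Conditions: LDA (2.2 equiv), THF, −78 °C; then 7, −78 → −50 °C; aq. NH4Cl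
Reagents that add atoms: none
Why: After the hydroxyl, LDA removes the most acidic ring hydrogen (C6–H between Br and OMe) without halogen–lithium exchange, and 1,2-addition of the aryllithium to the non-enolisable aldehyde should give the benzhydrol as a racemate whose centre is erased in step 6.

Step 6
Reactants: 8 rac-[6-bromo-4-({[tert-butyl(dimethyl)silyl]oxy}methyl)-3-(hydroxymethyl)-2-methoxyphenyl](2,4-dimethoxy-6-methylphenyl)methanol
Product: 9 4-bromo-6-({[tert-butyl(dimethyl)silyl]oxy}methyl)-3-(2,4-dimethoxy-6-methylbenzoyl)-2-methoxybenzaldehyde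
Conditions: Dess–Martin periodinane (3 equiv), CH2Cl2, 0 °C → rt
Reagents that add atoms: none
Why: Dess–Martin oxidation should convert the diaryl carbinol into the ring A aroyl ketone and the C4a hydroxymethyl group into the aldehyde in one operation, the two carbinols being meta on ring B and unable to form a lactol.

Step 7
Reactants: 10 4-methoxy-6-methyl-2H-pyran-2-one
Product: 11 6-(bromomethyl)-4-methoxy-2H-pyran-2-one
Conditions: NBS, (PhCO2)2 (cat.), PhCF3, reflux
Reagents that add atoms: N-bromosuccinimide, O=C1CCC(=O)N1Br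
Why: Wohl–Ziegler radical bromination of the C6 methyl group, which is allylic to the pyrone diene.

Step 8
Reactants: 9 4-bromo-6-({[tert-butyl(dimethyl)silyl]oxy}methyl)-3-(2,4-dimethoxy-6-methylbenzoyl)-2-methoxybenzaldehyde; 11 6-(bromomethyl)-4-methoxy-2H-pyran-2-one
Product: 13 6-({[tert-butyl(dimethyl)silyl]oxy}methyl)-3-(2,4-dimethoxy-6-methylbenzoyl)-2-methoxy-4-[(4-methoxy-2-oxo-2H-pyran-6-yl)methyl]benzaldehyde, via aryl pinacol boronate 12 (not isolated)
Conditions: B2pin2, PdCl2(dppf), KOAc, 1,4-dioxane, 85 °C; then 11, K3PO4, H2O, 60 °C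
Reagents that add atoms: bis(pinacolato)diboron, CC1(C)OB(OC1(C)C)B1OC(C)(C)C(C)(C)O1 (supplies the boryl group of 12 only)
Why: Miyaura borylation of the aryl bromide followed by Suzuki–Miyaura coupling of the boronate with the activated benzylic-type bromide should join C7 to the pyrone methylene, the aldehyde, the hindered ketone and the silyl ether being inert.

Step 9
Reactants: 13 6-({[tert-butyl(dimethyl)silyl]oxy}methyl)-3-(2,4-dimethoxy-6-methylbenzoyl)-2-methoxy-4-[(4-methoxy-2-oxo-2H-pyran-6-yl)methyl]benzaldehyde; 14 ethoxyethyne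
Product: 15 rac-6-{[5-({[tert-butyl(dimethyl)silyl]oxy}methyl)-2-(2,4-dimethoxy-6-methylbenzoyl)-4-(3-ethoxy-1-hydroxyprop-2-yn-1-yl)-3-methoxyphenyl]methyl}-4-methoxy-2H-pyran-2-one
Conditions: 14, n-BuLi, THF, −78 °C; CeCl3, −78 °C; then 13, −78 °C; pH 7 phosphate buffer
Reagents that add atoms: none
Why: 1,2-Addition of the ethoxyethynyl cerium reagent to the aldehyde, the organocerium being nucleophilic but weakly basic so that the acidic C7 methylene and the pyrone are left alone; the new carbinol centre is racemic and is removed in step 11.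

Step 10
Reactants: 15 rac-6-{[5-({[tert-butyl(dimethyl)silyl]oxy}methyl)-2-(2,4-dimethoxy-6-methylbenzoyl)-4-(3-ethoxy-1-hydroxyprop-2-yn-1-yl)-3-methoxyphenyl]methyl}-4-methoxy-2H-pyran-2-one
Product: 16 rac-6-{[2-(2,4-dimethoxy-6-methylbenzoyl)-4-(3-ethoxy-1-hydroxyprop-2-yn-1-yl)-5-(hydroxymethyl)-3-methoxyphenyl]methyl}-4-methoxy-2H-pyran-2-one
Conditions: TBAF, THF, 0 °C
Reagents that add atoms: none
Why: Fluoride cleavage of the silyl ether, carried out while the alkyne is still a base-stable ynol ether carbinol, so that the C1 hydroxyl is unmasked before any acid-sensitive ynone exists.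

Step 11
Reactants: 16 rac-6-{[2-(2,4-dimethoxy-6-methylbenzoyl)-4-(3-ethoxy-1-hydroxyprop-2-yn-1-yl)-5-(hydroxymethyl)-3-methoxyphenyl]methyl}-4-methoxy-2H-pyran-2-one
Product: 18 4-(2,4-dimethoxy-6-methylbenzoyl)-2-(3-ethoxyprop-2-ynoyl)-3-methoxy-5-[(4-methoxy-2-oxo-2H-pyran-6-yl)methyl]benzaldehyde, via hydroxymethyl ynone 17 (not isolated)
Conditions: MnO2 (activated, excess), CH2Cl2, rt; filtration; then Dess–Martin periodinane, NaHCO3, CH2Cl2, 0 °C
Reagents that add atoms: none
Why: MnO2 should oxidise the doubly activated (benzylic and propargylic) secondary carbinol ahead of the primary alcohol on the electron-poor ring, giving the ynone whose hemiketal form cannot be over-oxidised, and buffered Dess–Martin oxidation of the primary alcohol then gives the aldehyde under neutral conditions.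

Step 12
Reactants: 18 4-(2,4-dimethoxy-6-methylbenzoyl)-2-(3-ethoxyprop-2-ynoyl)-3-methoxy-5-[(4-methoxy-2-oxo-2H-pyran-6-yl)methyl]benzaldehyde
Product: 19 6-(2,4-dimethoxy-6-methylbenzoyl)-2-ethoxy-5-methoxy-7-[(4-methoxy-2-oxo-2H-pyran-6-yl)methyl]naphthalene-1,4-dione
Conditions: 2-(pentafluorophenyl)-6,7-dihydro-5H-pyrrolo[2,1-c][1,2,4]triazol-2-ium tetrafluoroborate (20 mol %), iPr2NEt (20 mol %), toluene (0.02 M), 4 Å molecular sieves, 25 → 40 °C, argon
Reagents that add atoms: none
Why: Proposed new method: the carbene from the triazolium salt adds to the C1 aldehyde and proton transfer gives the Breslow intermediate, whose nucleophilic C1 attacks C2, the ethoxy-bearing β-carbon of the ortho ynone; the allenolate is protonated at C3 and loss of the carbene leaves the C1 ketone, so that the C1–C2 bond and ring C form as the 2-ethoxy-1,4-dione with no change of oxidation level. The closest known reactions are the carbene-catalysed intramolecular Stetter reaction of ortho-tethered aldehydes and the carbene-catalysed hydroacylation of activated alkynes; an alkoxy ynone as acceptor is not established. Ring C closes in the 6-endo-dig mode and no stereocentre is formed. The step needs attack at C2 and not at C3 (5-exo-dig, leading to a 2-(ethoxymethylene)indane-1,3-dione); the polarisation of the push–pull alkyne secures this, since only attack at C2 gives the stabilised allenolate, and the placement of the aldehyde on C8a with the ynone on C4a fixes the oxygen on C2 next to C1 and away from the C5 oxygen. Side paths are addition of the free carbene to the ynone and oxidation of the Breslow intermediate by the product quinone; the electron-poor N-pentafluorophenyl triazolium, high dilution and a weak amine base (which also leaves the acidic C7 methylene alone) are chosen to suppress them.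

Step 13
Reactants: 19 6-(2,4-dimethoxy-6-methylbenzoyl)-2-ethoxy-5-methoxy-7-[(4-methoxy-2-oxo-2H-pyran-6-yl)methyl]naphthalene-1,4-dione
Product: 20 6-(2,4-dimethoxy-6-methylbenzoyl)-2-hydroxy-5-methoxy-7-[(4-methoxy-2-oxo-2H-pyran-6-yl)methyl]naphthalene-1,4-dione
Conditions: 2 M aq. HCl, THF, 50 °C
Reagents that add atoms: water, O
Why: Acid hydrolysis of the vinylogous ethyl ester by addition–elimination of water at C2, which the aryl and pyrone methyl ethers should survive.

Step 14
Reactants: 20 6-(2,4-dimethoxy-6-methylbenzoyl)-2-hydroxy-5-methoxy-7-[(4-methoxy-2-oxo-2H-pyran-6-yl)methyl]naphthalene-1,4-dione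
Product: 21 6-(2,4-dihydroxy-6-methylbenzoyl)-2,5-dihydroxy-7-[(4-hydroxy-2-oxo-2H-pyran-6-yl)methyl]naphthalene-1,4-dione (target)
Conditions: BBr3 (10 equiv), CH2Cl2, −78 °C → rt; then H2O
Reagents that add atoms: none
Why: Lewis-acid ether cleavage, in which BBr3 should remove the three aryl methyl ethers (each ortho or para to a carbonyl) and the pyrone 4-O-methyl group (a vinylogous methyl ester) by bromide attack on methyl.

**Compound list**

1 | 3-methoxybenzyl alcohol | COc1cccc(CO)c1 | starting material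
2 | 7-methoxy-2-benzofuran-1(3H)-one | COc1cccc2c1C(=O)OC2 | intermediate
3 | 7-methoxy-5-(4,4,5,5-tetramethyl-1,3,2-dioxaborolan-2-yl)-2-benzofuran-1(3H)-one (not isolated) | COc1cc(B2OC(C)(C)C(C)(C)O2)cc2c1C(=O)OC2 | intermediate
4 | 5-bromo-7-methoxy-2-benzofuran-1(3H)-one | COc1cc(Br)cc2c1C(=O)OC2 | intermediate
5 | (5-bromo-3-methoxy-1,2-phenylene)dimethanol | COc1cc(Br)cc(CO)c1CO | intermediate
6 | [4-bromo-2-({[tert-butyl(dimethyl)silyl]oxy}methyl)-6-methoxyphenyl]methanol | COc1cc(Br)cc(CO[Si](C)(C)C(C)(C)C)c1CO | intermediate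
7 | 2,4-dimethoxy-6-methylbenzaldehyde | Cc1cc(OC)cc(OC)c1C=O | starting material
8 | rac-[6-bromo-4-({[tert-butyl(dimethyl)silyl]oxy}methyl)-3-(hydroxymethyl)-2-methoxyphenyl](2,4-dimethoxy-6-methylphenyl)methanol | COc1c(C(O)c2c(C)cc(OC)cc2OC)c(Br)cc(CO[Si](C)(C)C(C)(C)C)c1CO | intermediate
9 | 4-bromo-6-({[tert-butyl(dimethyl)silyl]oxy}methyl)-3-(2,4-dimethoxy-6-methylbenzoyl)-2-methoxybenzaldehyde | COc1c(C(=O)c2c(C)cc(OC)cc2OC)c(Br)cc(CO[Si](C)(C)C(C)(C)C)c1C=O | intermediate
10 | 4-methoxy-6-methyl-2H-pyran-2-one | COc1cc(C)oc(=O)c1 | starting material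
11 | 6-(bromomethyl)-4-methoxy-2H-pyran-2-one | COc1cc(CBr)oc(=O)c1 | intermediate
12 | 6-({[tert-butyl(dimethyl)silyl]oxy}methyl)-3-(2,4-dimethoxy-6-methylbenzoyl)-2-methoxy-4-(4,4,5,5-tetramethyl-1,3,2-dioxaborolan-2-yl)benzaldehyde (not isolated) | COc1c(C(=O)c2c(C)cc(OC)cc2OC)c(B2OC(C)(C)C(C)(C)O2)cc(CO[Si](C)(C)C(C)(C)C)c1C=O | intermediate
13 | 6-({[tert-butyl(dimethyl)silyl]oxy}methyl)-3-(2,4-dimethoxy-6-methylbenzoyl)-2-methoxy-4-[(4-methoxy-2-oxo-2H-pyran-6-yl)methyl]benzaldehyde | COc1c(C(=O)c2c(C)cc(OC)cc2OC)c(Cc2cc(OC)cc(=O)o2)cc(CO[Si](C)(C)C(C)(C)C)c1C=O | intermediate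
14 | ethoxyethyne | CCOC#C | starting material
15 | rac-6-{[5-({[tert-butyl(dimethyl)silyl]oxy}methyl)-2-(2,4-dimethoxy-6-methylbenzoyl)-4-(3-ethoxy-1-hydroxyprop-2-yn-1-yl)-3-methoxyphenyl]methyl}-4-methoxy-2H-pyran-2-one | CCOC#CC(O)c1c(OC)c(C(=O)c2c(C)cc(OC)cc2OC)c(Cc2cc(OC)cc(=O)o2)cc1CO[Si](C)(C)C(C)(C)C | intermediate
16 | rac-6-{[2-(2,4-dimethoxy-6-methylbenzoyl)-4-(3-ethoxy-1-hydroxyprop-2-yn-1-yl)-5-(hydroxymethyl)-3-methoxyphenyl]methyl}-4-methoxy-2H-pyran-2-one | CCOC#CC(O)c1c(OC)c(C(=O)c2c(C)cc(OC)cc2OC)c(Cc2cc(OC)cc(=O)o2)cc1CO | intermediate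
17 | 6-{[2-(2,4-dimethoxy-6-methylbenzoyl)-4-(3-ethoxyprop-2-ynoyl)-5-(hydroxymethyl)-3-methoxyphenyl]methyl}-4-methoxy-2H-pyran-2-one (open form, in equilibrium with its cyclic hemiketal; not isolated) | CCOC#CC(=O)c1c(OC)c(C(=O)c2c(C)cc(OC)cc2OC)c(Cc2cc(OC)cc(=O)o2)cc1CO | intermediate
18 | 4-(2,4-dimethoxy-6-methylbenzoyl)-2-(3-ethoxyprop-2-ynoyl)-3-methoxy-5-[(4-methoxy-2-oxo-2H-pyran-6-yl)methyl]benzaldehyde | CCOC#CC(=O)c1c(OC)c(C(=O)c2c(C)cc(OC)cc2OC)c(Cc2cc(OC)cc(=O)o2)cc1C=O | intermediate
19 | 6-(2,4-dimethoxy-6-methylbenzoyl)-2-ethoxy-5-methoxy-7-[(4-methoxy-2-oxo-2H-pyran-6-yl)methyl]naphthalene-1,4-dione | CCOC1=CC(=O)c2c(OC)c(C(=O)c3c(C)cc(OC)cc3OC)c(Cc3cc(OC)cc(=O)o3)cc2C1=O | intermediate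
20 | 6-(2,4-dimethoxy-6-methylbenzoyl)-2-hydroxy-5-methoxy-7-[(4-methoxy-2-oxo-2H-pyran-6-yl)methyl]naphthalene-1,4-dione | OC1=CC(=O)c2c(OC)c(C(=O)c3c(C)cc(OC)cc3OC)c(Cc3cc(OC)cc(=O)o3)cc2C1=O | intermediate
21 | 6-(2,4-dihydroxy-6-methylbenzoyl)-2,5-dihydroxy-7-[(4-hydroxy-2-oxo-2H-pyran-6-yl)methyl]naphthalene-1,4-dione | Cc1cc(O)cc(O)c1C(=O)c1c(Cc2cc(O)cc(=O)o2)cc2c(c1O)C(=O)C=C(O)C2=O | target

**Step count and risks**

Total step count: 14. Longest linear sequence: 13 steps (steps 1–6 and 8–14; step 7 prepares the pyrone bromide).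

Steps most likely to fail:

1. Step 12 (proposed new method). The Breslow intermediate may attack C3 instead of C2, the free carbene may be consumed by addition to the alkoxy ynone, or the product quinone may oxidise the Breslow intermediate and stall turnover. The fallback uses known chemistry, sets out from compound 13 and returns at compound 20.
   - MeTi(OiPr)3 in THF at −20 °C should add to the aldehyde alone to give the secondary carbinol F1, and Dess–Martin oxidation gives the methyl ketone F2.
   - TBAF frees the benzylic alcohol F3, and CBr4/PPh3 converts it into the benzylic bromide F4.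
   - Palladium-catalysed methoxycarbonylation (PdCl2(PPh3)2, CO, MeOH, iPr2NEt) gives the methyl arylacetate F5.
   - NaH in THF closes ring C by Claisen condensation of the acetyl enolate (C3) onto the ester carbon (C2), giving the naphthalene-1,3-diol F6.
   - Oxidation with Fremy's salt, ON(SO3K)2, in buffered aqueous acetone introduces the C1 carbonyl para to the C4 hydroxyl and should give 20, which goes on to step 14.

2. Step 11. The primary carbinol may be oxidised before the secondary one, after which lactol formation and over-oxidation to a lactone would follow; the hemiketal form of 17 may also collapse with loss of the ynol ether. The fallback sets out from compound 15 and returns at compound 17, so that a free secondary carbinol never meets the aldehyde. MnO2 oxidises the propargylic carbinol with the silyl ether still in place to give the silyl-protected ynone F7; HF·pyridine buffered with pyridine in THF at 0 °C removes the silyl group to give 17, and buffered Dess–Martin oxidation gives 18.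

3. Step 8. Bromide 11 may hydrolyse under the aqueous base, boronate 12 may protodeboronate next to the bulky aroyl group, or the acidic methylene of 13 may be alkylated a second time. The fallback sets out from compound 9 and returns at compound 13 with the polarity of the partners reversed and no base. Bromide 11 is converted with (Bu3Sn)2 and Pd(PPh3)4 into the pyronylmethyl stannane F8, and Stille coupling of F8 with aryl bromide 9 (Pd(PPh3)4, CuI, DMF, 80 °C) should give 13.

Further compounds
F1 | step 12 | rac-6-{[5-({[tert-butyl(dimethyl)silyl]oxy}methyl)-2-(2,4-dimethoxy-6-methylbenzoyl)-4-(1-hydroxyethyl)-3-methoxyphenyl]methyl}-4-methoxy-2H-pyran-2-one | CC(O)c1c(OC)c(C(=O)c2c(C)cc(OC)cc2OC)c(Cc2cc(OC)cc(=O)o2)cc1CO[Si](C)(C)C(C)(C)C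
F2 | step 12 | 6-{[4-acetyl-5-({[tert-butyl(dimethyl)silyl]oxy}methyl)-2-(2,4-dimethoxy-6-methylbenzoyl)-3-methoxyphenyl]methyl}-4-methoxy-2H-pyran-2-one | CC(=O)c1c(OC)c(C(=O)c2c(C)cc(OC)cc2OC)c(Cc2cc(OC)cc(=O)o2)cc1CO[Si](C)(C)C(C)(C)C
F3 | step 12 | 6-{[4-acetyl-2-(2,4-dimethoxy-6-methylbenzoyl)-5-(hydroxymethyl)-3-methoxyphenyl]methyl}-4-methoxy-2H-pyran-2-one | CC(=O)c1c(OC)c(C(=O)c2c(C)cc(OC)cc2OC)c(Cc2cc(OC)cc(=O)o2)cc1CO
F4 | step 12 | 6-{[4-acetyl-5-(bromomethyl)-2-(2,4-dimethoxy-6-methylbenzoyl)-3-methoxyphenyl]methyl}-4-methoxy-2H-pyran-2-one | CC(=O)c1c(OC)c(C(=O)c2c(C)cc(OC)cc2OC)c(Cc2cc(OC)cc(=O)o2)cc1CBr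
F5 | step 12 | methyl {2-acetyl-4-(2,4-dimethoxy-6-methylbenzoyl)-3-methoxy-5-[(4-methoxy-2-oxo-2H-pyran-6-yl)methyl]phenyl}acetate | CC(=O)c1c(OC)c(C(=O)c2c(C)cc(OC)cc2OC)c(Cc2cc(OC)cc(=O)o2)cc1CC(=O)OC
F6 | step 12 | 6-{[3-(2,4-dimethoxy-6-methylbenzoyl)-5,7-dihydroxy-4-methoxynaphthalen-2-yl]methyl}-4-methoxy-2H-pyran-2-one | COc1c(C(=O)c2c(C)cc(OC)cc2OC)c(Cc2cc(OC)cc(=O)o2)cc2cc(O)cc(O)c12
F7 | step 11 | 6-{[5-({[tert-butyl(dimethyl)silyl]oxy}methyl)-2-(2,4-dimethoxy-6-methylbenzoyl)-4-(3-ethoxyprop-2-ynoyl)-3-methoxyphenyl]methyl}-4-methoxy-2H-pyran-2-one | CCOC#CC(=O)c1c(OC)c(C(=O)c2c(C)cc(OC)cc2OC)c(Cc2cc(OC)cc(=O)o2)cc1CO[Si](C)(C)C(C)(C)C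
F8 | step 8 | 4-methoxy-6-[(tributylstannyl)methyl]-2H-pyran-2-one | CCCC[Sn](CCCC)(CCCC)Cc1cc(OC)cc(=O)o1
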